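## Structural features

The target (17) is a chalcone. Ring A is a phloroglucinol-type benzene substituted on five of its six carbons (acyl at C1', OH at C2' and C4', side chain at C3', OMe at C6', hydrogen only at C5'), and it is joined through C1' to an (E)-propenone bridge whose β-carbon carries ring B, a 4-hydroxyphenyl group. C3', which lies between the two phenolic carbons, bears a (Z)-3-hydroxy-3-methylbut-1-enyl chain: the cis alkene C1''=C2'' and the tertiary carbinol C3''. There is no stereocentre; the stereochemical content is two alkene geometries, the stable E enone and the less stable Z styrenyl alkene, which sits between a di-ortho-substituted aryl carbon and a fully substituted carbon. The fragile part is the Z-allylic tertiary alcohol next to the C2' and C4' hydroxyls: acid ionises it and a phenol closes onto C3'' to give a 2,2-dimethyl-2H-chromene, while light, acid or metal hydrides can turn Z into E. In addition, the 2'-hydroxychalcone can close to a flavanone, and the electron-rich ring A is easily oxidised. The real difficulty is twofold: to write the Z alkene in a crowded position, and then to attach the cinnamoyl group to the last free, hindered carbon of ring A without acid and without losing the geometry or starting a cyclisation. The key step uses the fact that the oxygen on C2' (equivalently C4') and the oxygen on C3'' can both be bonded to one silicon atom, which places C1''=C2'' in an eight-membered ring (Si, O, C2', C3', C1'', C2'', C3'', O) that holds only a cis double bond; before the acyl group is present, ring A also has a mirror plane through C3' and C6', so its two phenols are equivalent.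

## Logic of the disconnections

17 ⇒ 16. The five O–Si bonds that mask O2', O3'', O4' and the ring B oxygen are cut. The free phenol/Z-allylic alcohol array and the 2'-hydroxychalcone are the acid- and base-sensitive parts and should exist only in the last flask. Every earlier intermediate is then neutral and lipophilic. The forward step must be one fluoride treatment, buffered so that neither chromene nor flavanone formation can begin.

16 ⇒ 15. The ketone on C1' is traced back to a secondary carbinol. The aryl–carbonyl bond is most simply made by adding an aryl anion to an aldehyde. The forward step needs a neutral oxidant that acts only on a benzylic, allylic alcohol.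

15 ⇒ 10 + 12 (through 13 and 14). The C1'–C(carbinol) bond is cut. Electrophilic acylation of ring A would need acid, which the tertiary allylic ether cannot bear, so the polarity is reversed and ring A becomes the nucleophile. This splits the molecule into a ring A piece and the complete three-carbon/ring B unit with its E alkene in place. The forward step demands that halogen–lithium exchange outrun attack at silicon, that silicon not move from oxygen to carbon in 13, and that 14 be protonated before silicon can move to its oxygen.

12 ⇒ 11. The ArO–Si bond of ring B is cut. The silyl group only removes an acidic proton and leaves with the same fluoride as the tethers.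

10 ⇒ 9. The C–I bond at the future C1' is cut. Introducing the halogen after the metathesis keeps the metathesis substrate symmetric. The forward step needs substitution on the arene to be faster than attack on two alkenes; both free ring positions lead to 17, so regiochemistry affects tidiness only.

9 ⇒ 8 (key disconnection). The C1''=C2'' bond is cut inside the eight-membered silaketal. One operation then supplies the Z alkene, the ring and the protection of O2' and O3'', and 8 contains only terminal alkenes and no stereochemical element. The forward step demands ring closure between two hindered alkenes in preference to intermolecular metathesis.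

8 ⇒ 7. The terminal carbon of the styrene is removed, returning a formyl group. The forward step is methylenation of a di-ortho-substituted aldehyde that must spare aryl silyl ethers.

7 ⇒ 2 + 6. Both ArO–Si bonds are cut. Identical tethers on the two equivalent phenols make a monoprotection unnecessary. The forward step demands complete silylation of two hindered, hydrogen-bonded phenols.

6 ⇒ 3 + 4 (through 5). The Si–O bond to the tertiary carbon is cut. Attaching the hindered alcohol first makes monosubstitution of the dichlorosilane clean, because a second bulky alkoxide should not enter.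

2 ⇒ 1. The O–CH3 bond on the oxygen para to the formyl group is cut. The forward step demands selectivity for the one hydroxyl that is not hydrogen-bonded to the carbonyl group.

## Other disconnections considered

Alternative 1: The cut removes both methyl groups from C3'' and folds C3'' back onto a ring A oxygen as a lactone. The side chain then becomes C2–C3–C4 of the coumarin 5-hydroxy-7-methoxy-2-oxo-2H-chromene-6-carbaldehyde A2, whose endocyclic C3=C4 bond is necessarily cis. In the forward key step, excess MeMgBr with CeCl3 would add twice to the lactone carbonyl (the ring opens after the first addition and the freed ketone takes the second methyl) and once to the formyl group, giving the racemic tetraol A1. Oxidation of the secondary carbinol to the methyl ketone A3 and a Claisen–Schmidt condensation with 4-hydroxybenzaldehyde A4 would complete the chalcone.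
- In favour: the Z geometry is dictated by a ring exactly as in the chosen plan, so on stereocontrol the two are equal. The reagents are cheap, and neither dilution nor ruthenium is needed. The step count could fall below ten, and on that point this alternative is the better one.
- Against: A1 exposes at once the Z-allylic tertiary alcohol beside two free phenols, the arrangement that closes to a chromene with a trace of acid. It must then survive an oxidation that has to spare an electron-rich ring and a strongly basic condensation. Conjugate addition to A2 and deactivation by the C5 phenoxide also threaten the key step.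
- Comparison: mechanistically this plan makes C–CH3 bonds by polar addition, whereas the chosen plan makes C1''=C2'' itself. Structurally, the silicon tether of the chosen plan stays on as the protecting group for the fragile array until the last step, whereas the lactone template is consumed in the step that uses it.

Alternative 2: The cut runs through ring A (C2'–C3' and C4'–C5', with C1'–C2' broken and re-formed). The ring is assembled from 3-methoxycyclobut-2-en-1-one A6 and a siloxyalkyne that already carries the Z side chain, triethyl{[(3Z)-2-methyl-6-{[tri(propan-2-yl)silyl]oxy}hex-3-en-5-yn-2-yl]oxy}silane A7. On heating, A6 would open (4π electrocyclic) to a vinylketene, add to the alkyne of A7 by [2+2] cycloaddition, reopen to a dienylketene, close by 6π electrocyclisation and tautomerise to the phenol A5.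
- In favour: ring A is formed with every oxygen in place and with the two phenols differentiated (free OH on C2', silyl ether on C4'). That is better than the chosen plan for a regiodefined substitution at C1'. The step needs no metal and the union is convergent.
- Against: the Z geometry is not created by the key step. It must be built into A7 beforehand (for example by semi-hydrogenation over Pd/CaCO3 poisoned with Pb(OAc)2) and then survive prolonged heating next to ketene intermediates. The alkenyl group on the alkyne gives those intermediates a further conjugated π system and hence competing pericyclic outlets. A7 is a sensitive ynol silyl ether that would take several steps.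
- Comparison: on structure, both plans leave the C1' acyl group for later and are equal there. On mechanism, the chosen plan lets ring strain fix the geometry in the bond-forming event, which is the more secure control. On step economy, this route is expected to be longer because of A7.

Alternative 3: The cut removes the carbonyl carbon as carbon monoxide A11, breaking C1'–C(=O) and C(=O)–Cα. It leaves the ring A iodide (3Z)-4-[2,6-bis({[tert-butyl(dimethyl)silyl]oxy})-3-iodo-4-methoxyphenyl]-2-methylbut-3-en-2-ol A9 and the (E)-styrylboronate A10. Forward, Pd(PPh3)4 and K2CO3 under A11 would take A9 through oxidative addition to zerovalent palladium, insertion of A11 to an aroyl complex of divalent palladium, transmetalation with A10 and reductive elimination to the tris-silyl chalcone A8.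
- In favour: the enone is formed at the right oxidation level in one step, with no aryllithium and no separate oxidation. For this bond it is better than steps 8 and 9 of the chosen plan. The di-ortho-substituted aryl group favours CO insertion over direct coupling, and the union is convergent.
- Against: the step does nothing for the real problem, the Z alkene. That alkene must already be present in A9 with its tertiary hydroxyl free, so a separate stereodefining operation and a selective protection scheme are still needed upstream. Carbonate at elevated temperature beside aryl silyl ethers and a free tertiary alcohol invites silyl transfer, and palladium hydrides could erode the Z geometry.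
- Comparison: structurally the two plans address different bonds and are complementary. The chosen plan supplies what this one lacks, and the carbonylative coupling is kept in reserve as the fallback for step 8. The endgame is one step shorter; the total depends on an unspecified route to A9.

Key step: step 5

Assumption: iodination of 9 is taken to occur at the ring A position next to the ring silaketal oxygen (C10, the later C1'); substitution at the other free position would give an isomer that the same steps carry to the same target 17.

## Route

Step 1
Reactants: 1 2,4,6-trihydroxybenzaldehyde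
Product: 2 2,6-dihydroxy-4-methoxybenzaldehyde
Conditions: Me2SO4 (1.0 equiv), K2CO3 (1.0 equiv), acetone, 0 °C → rt
Reagents that add atoms: dimethyl sulfate, COS(=O)(=O)OC
Why: Williamson O-methylation; the C4 hydroxyl is the most acidic (para to the formyl group) and the only one not engaged in a hydrogen bond to the carbonyl oxygen, so one equivalent of base and of a hard methylating agent should alkylate it in preference to the two ortho hydroxyls.

Step 2
Reactants: 3 2-methylbut-3-en-2-ol; 4 dichlorodi(propan-2-yl)silane
Product: 6 chloro[(2-methylbut-3-en-2-yl)oxy]di(propan-2-yl)silane, via lithium 2-methylbut-3-en-2-olate 5 (not isolated)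
Conditions: 3, n-BuLi (1.0 equiv), THF, −78 → 0 °C; added to 4 (1.5 equiv), THF, −78 °C → rt; distillation
Reagents that add atoms: none
Why: Nucleophilic substitution at silicon by a lithium tert-alkoxide; once one chloride is replaced, the silicon carries two isopropyl groups and a tert-alkoxy group, so a second bulky alkoxide should not enter and the monochloride can be purified by distillation.

Step 3
Reactants: 2 2,6-dihydroxy-4-methoxybenzaldehyde; 6 chloro[(2-methylbut-3-en-2-yl)oxy]di(propan-2-yl)silane (2.5 equiv)
Product: 7 4-methoxy-2,6-bis({[(2-methylbut-3-en-2-yl)oxy]di(propan-2-yl)silyl}oxy)benzaldehyde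
Conditions: imidazole, DMAP (cat.), DMF, rt → 40 °C
Reagents that add atoms: none
Why: Base-mediated O-silylation of phenols with nucleophilic catalysis by DMAP; the phenols ortho to the formyl group are hydrogen-bonded and hindered, hence the excess of 6 and gentle warming, and the product keeps the mirror symmetry of 2.

Step 4
Reactants: 7 4-methoxy-2,6-bis({[(2-methylbut-3-en-2-yl)oxy]di(propan-2-yl)silyl}oxy)benzaldehyde
Product: 8 2-ethenyl-5-methoxy-1,3-bis({[(2-methylbut-3-en-2-yl)oxy]di(propan-2-yl)silyl}oxy)benzene
Conditions: Ph3PCH3Br, KN(SiMe3)2, THF, 0 °C; then 7, −78 → 0 °C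
Reagents that add atoms: methyltriphenylphosphonium bromide, C[P+](c1ccccc1)(c1ccccc1)c1ccccc1.[Br-]
Why: Wittig methylenation; the small non-stabilised ylide can reach the formyl carbon from the faces of the ring although both ortho positions are occupied, and the hindered diisopropylsilyl ethers should resist the ylide at low temperature. The aldehyde has no enolisable proton.

Step 5
Reactants: 8 2-ethenyl-5-methoxy-1,3-bis({[(2-methylbut-3-en-2-yl)oxy]di(propan-2-yl)silyl}oxy)benzene
Product: 9 (5Z)-9-methoxy-4,4-dimethyl-7-({[(2-methylbut-3-en-2-yl)oxy]di(propan-2-yl)silyl}oxy)-2,2-di(propan-2-yl)-4H-1,3,2-benzodioxasilocine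
Conditions: RuCl2(=CHPh)(H2IMes)(PCy3) (second-generation Grubbs catalyst, 10 mol%), toluene (0.002 M), 80 °C, Ar sparge
Reagents that add atoms: none
Why: Ring-closing olefin metathesis: loss of PCy3 gives the 14-electron ruthenium alkylidene, which exchanges with a terminal alkene of 8 (most likely the styrene CH2) by [2+2] cycloaddition and cycloreversion and then closes through a ruthenacyclobutane onto the vinyl group of a tether, releasing ethene and Ru=CH2 as chain carrier. The closest known reaction type is temporary-silicon-tethered ring-closing metathesis of bis-alkoxysilanes to seven- and eight-membered cyclic silaketals with cis alkenes. The ring is closed at C1''=C2'' as an eight-membered ring (Si, O, C2', C3', C1'', C2'', C3'', O) by metathesis of a 1,9-diene, helped by the two coplanar arene carbons, the gem-dimethyl group, the long Si–O bonds and the bulky isopropyl groups, which together hold the alkene ends close. No stereocentre is formed; the only stereochemical element, the alkene geometry, is fixed as Z because a benzo-fused eight-membered ring cannot span a trans alkene. The step needs ring closure in preference to cross-metathesis, and this is secured by high dilution, by removal of ethene and by the fact that a di-ortho-substituted styrene and a vinyl group on a fully substituted carbon are both poor partners for homodimerisation or for closure of the two tethers onto each other. Site selectivity does not arise, because the two tethers are related by the mirror plane through C3' and C6' and give the same product, and the spare tether can afterwards only enter a degenerate exchange that regenerates 9. Neither alkene has an allylic hydrogen, so alkene migration by ruthenium hydrides has no pathway, and the silyl ethers and the aryl methyl ether are inert to the carbene.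

Step 6
Reactants: 9 (5Z)-9-methoxy-4,4-dimethyl-7-({[(2-methylbut-3-en-2-yl)oxy]di(propan-2-yl)silyl}oxy)-2,2-di(propan-2-yl)-4H-1,3,2-benzodioxasilocine
Product: 10 (5Z)-10-iodo-9-methoxy-4,4-dimethyl-7-({[(2-methylbut-3-en-2-yl)oxy]di(propan-2-yl)silyl}oxy)-2,2-di(propan-2-yl)-4H-1,3,2-benzodioxasilocine
Conditions: NIS (1.05 equiv), MeCN–CH2Cl2, 0 °C, dark
Reagents that add atoms: N-iodosuccinimide, O=C1CCC(=O)N1I
Why: Electrophilic aromatic iodination of a ring with three oxygen donors, each free position being ortho to two of them and para to the third; C10 is expected to react because the silicon on the neighbouring ring oxygen is tied back into the eight-membered ring, whereas the acyclic silyl ether shields C8. The acid-free conditions spare the tertiary allylic silyl ethers, and both alkenes (one twisted out of conjugation in the ring, one a vinyl group beside a C–O bond) should react more slowly than the arene.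

Step 7
Reactants: 11 (2E)-3-(4-hydroxyphenyl)prop-2-enal
Product: 12 (2E)-3-(4-{[tert-butyl(dimethyl)silyl]oxy}phenyl)prop-2-enal
Conditions: TBSCl, imidazole, CH2Cl2, 0 °C → rt
Reagents that add atoms: tert-butyl(chloro)dimethylsilane, CC(C)(C)[Si](C)(C)Cl
Why: Standard silylation of a phenol; it removes the acidic proton that would quench the aryllithium of step 8, and the silyl ether leaves in the same fluoride step as the tethers.

Step 8
Reactants: 10 (5Z)-10-iodo-9-methoxy-4,4-dimethyl-7-({[(2-methylbut-3-en-2-yl)oxy]di(propan-2-yl)silyl}oxy)-2,2-di(propan-2-yl)-4H-1,3,2-benzodioxasilocine; 12 (2E)-3-(4-{[tert-butyl(dimethyl)silyl]oxy}phenyl)prop-2-enal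
Product: 15 (2E)-3-(4-{[tert-butyl(dimethyl)silyl]oxy}phenyl)-1-[(5Z)-9-methoxy-4,4-dimethyl-7-({[(2-methylbut-3-en-2-yl)oxy]di(propan-2-yl)silyl}oxy)-2,2-di(propan-2-yl)-4H-1,3,2-benzodioxasilocin-10-yl]prop-2-en-1-ol (racemic), via the aryllithium 13 (not isolated), via the lithium alkoxide 14 (not isolated)
Conditions: n-BuLi (1.05 equiv), THF, −78 °C, 5 min; then 12, −78 °C; AcOH, −78 °C
Reagents that add atoms: none
Why: Iodine–lithium exchange followed by 1,2-addition of the hard aryllithium to the enal. The only silicon ortho to the carbanion is held in the eight-membered ring, away from the in-plane lone pair, so silyl migration from oxygen to carbon has no accessible geometry, and protonation at −78 °C is meant to forestall migration of silicon to the new alkoxide. The carbinol stereocentre is formed without control and is erased in step 9.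

Step 9
Reactants: 15 the racemic carbinol from step 8
Product: 16 (2E)-3-(4-{[tert-butyl(dimethyl)silyl]oxy}phenyl)-1-[(5Z)-9-methoxy-4,4-dimethyl-7-({[(2-methylbut-3-en-2-yl)oxy]di(propan-2-yl)silyl}oxy)-2,2-di(propan-2-yl)-4H-1,3,2-benzodioxasilocin-10-yl]prop-2-en-1-one
Conditions: MnO2 (activated, excess), CH2Cl2, rt
Reagents that add atoms: none
Why: MnO2 oxidation of an alcohol that is both benzylic and allylic; the neutral, heterogeneous oxidant should leave the silyl ethers, the other alkenes and the electron-rich ring alone.

Step 10
Reactants: 16 the fully silylated chalcone from step 9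
Product: 17 (2E)-1-{2,4-dihydroxy-3-[(1Z)-3-hydroxy-3-methylbut-1-en-1-yl]-6-methoxyphenyl}-3-(4-hydroxyphenyl)prop-2-en-1-one
Conditions: Bu4NF (6 equiv), AcOH (6 equiv), THF, 0 °C → rt; pH 7 buffer
Reagents that add atoms: none
Why: Fluoride-driven cleavage of all five Si–O bonds, the aryl oxides leaving first and the tertiary alkoxides following from the fluorosilyl ethers. Acetic acid protonates the liberated phenoxides, which guards against oxa-Michael closure to a flavanone, while the medium stays far from the acidity that would close the Z-allylic alcohol onto a phenol; neither alkene geometry is touched.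

## Compound list

1 | 2,4,6-trihydroxybenzaldehyde | O=Cc1c(O)cc(O)cc1O | starting material
2 | 2,6-dihydroxy-4-methoxybenzaldehyde | COc1cc(O)c(C=O)c(O)c1 | intermediate
3 | 2-methylbut-3-en-2-ol | C=CC(C)(C)O | starting material
4 | dichlorodi(propan-2-yl)silane | CC(C)[Si](Cl)(Cl)C(C)C | starting material
5 | lithium 2-methylbut-3-en-2-olate (not isolated) | C=CC(C)(C)[O-].[Li+] | intermediate
6 | chloro[(2-methylbut-3-en-2-yl)oxy]di(propan-2-yl)silane | C=CC(C)(C)O[Si](Cl)(C(C)C)C(C)C | intermediate
7 | 4-methoxy-2,6-bis({[(2-methylbut-3-en-2-yl)oxy]di(propan-2-yl)silyl}oxy)benzaldehyde | COc1cc(O[Si](C(C)C)(C(C)C)OC(C)(C)C=C)c(C=O)c(O[Si](C(C)C)(C(C)C)OC(C)(C)C=C)c1 | intermediate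
8 | 2-ethenyl-5-methoxy-1,3-bis({[(2-methylbut-3-en-2-yl)oxy]di(propan-2-yl)silyl}oxy)benzene | COc1cc(O[Si](C(C)C)(C(C)C)OC(C)(C)C=C)c(C=C)c(O[Si](C(C)C)(C(C)C)OC(C)(C)C=C)c1 | intermediate
9 | (5Z)-9-methoxy-4,4-dimethyl-7-({[(2-methylbut-3-en-2-yl)oxy]di(propan-2-yl)silyl}oxy)-2,2-di(propan-2-yl)-4H-1,3,2-benzodioxasilocine (ring O1–Si2–O3–C4Me2–C5H=C6H fused to ring A) | COc1cc2O[Si](C(C)C)(C(C)C)OC(C)(C)/C=C\c2c(O[Si](C(C)C)(C(C)C)OC(C)(C)C=C)c1 | intermediate
10 | (5Z)-10-iodo-9-methoxy-4,4-dimethyl-7-({[(2-methylbut-3-en-2-yl)oxy]di(propan-2-yl)silyl}oxy)-2,2-di(propan-2-yl)-4H-1,3,2-benzodioxasilocine | COc1c(I)c2O[Si](C(C)C)(C(C)C)OC(C)(C)/C=C\c2c(O[Si](C(C)C)(C(C)C)OC(C)(C)C=C)c1 | intermediate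
11 | (2E)-3-(4-hydroxyphenyl)prop-2-enal | O=C/C=C/c1ccc(O)cc1 | starting material
12 | (2E)-3-(4-{[tert-butyl(dimethyl)silyl]oxy}phenyl)prop-2-enal | O=C/C=C/c1ccc(O[Si](C)(C)C(C)(C)C)cc1 | intermediate
13 | [(5Z)-9-methoxy-4,4-dimethyl-7-({[(2-methylbut-3-en-2-yl)oxy]di(propan-2-yl)silyl}oxy)-2,2-di(propan-2-yl)-4H-1,3,2-benzodioxasilocin-10-yl]lithium (not isolated) | COc1c([Li])c2O[Si](C(C)C)(C(C)C)OC(C)(C)/C=C\c2c(O[Si](C(C)C)(C(C)C)OC(C)(C)C=C)c1 | intermediate
14 | lithium alkoxide of 15, racemic (not isolated) | COc1c(C([O-])/C=C/c3ccc(O[Si](C)(C)C(C)(C)C)cc3)c2O[Si](C(C)C)(C(C)C)OC(C)(C)/C=C\c2c(O[Si](C(C)C)(C(C)C)OC(C)(C)C=C)c1.[Li+] | intermediate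
15 | (2E)-3-(4-{[tert-butyl(dimethyl)silyl]oxy}phenyl)-1-[(5Z)-9-methoxy-4,4-dimethyl-7-({[(2-methylbut-3-en-2-yl)oxy]di(propan-2-yl)silyl}oxy)-2,2-di(propan-2-yl)-4H-1,3,2-benzodioxasilocin-10-yl]prop-2-en-1-ol (racemic) | COc1c(C(O)/C=C/c3ccc(O[Si](C)(C)C(C)(C)C)cc3)c2O[Si](C(C)C)(C(C)C)OC(C)(C)/C=C\c2c(O[Si](C(C)C)(C(C)C)OC(C)(C)C=C)c1 | intermediate
16 | (2E)-3-(4-{[tert-butyl(dimethyl)silyl]oxy}phenyl)-1-[(5Z)-9-methoxy-4,4-dimethyl-7-({[(2-methylbut-3-en-2-yl)oxy]di(propan-2-yl)silyl}oxy)-2,2-di(propan-2-yl)-4H-1,3,2-benzodioxasilocin-10-yl]prop-2-en-1-one | COc1c(C(=O)/C=C/c3ccc(O[Si](C)(C)C(C)(C)C)cc3)c2O[Si](C(C)C)(C(C)C)OC(C)(C)/C=C\c2c(O[Si](C(C)C)(C(C)C)OC(C)(C)C=C)c1 | intermediate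
17 | (2E)-1-{2,4-dihydroxy-3-[(1Z)-3-hydroxy-3-methylbut-1-en-1-yl]-6-methoxyphenyl}-3-(4-hydroxyphenyl)prop-2-en-1-one | COc1cc(O)c(/C=C\C(C)(C)O)c(O)c1C(=O)/C=C/c1ccc(O)cc1 | target

## Step count and least certain steps

Total step count: 10. Longest linear sequence: 8 steps (steps 1, 3, 4, 5, 6, 8, 9 and 10, from 1 to 17); steps 2 and 7 are side branches.

Step 5 (key step). The most likely failure is that the ring does not close. The propagating ruthenium alkylidene sits on a di-ortho-substituted benzylidene and must engage a vinyl group on a fully substituted carbon, so catalyst decomposition may outpace turnover; intermolecular metathesis may take over if the eight-membered ring is more strained than assumed. The fallback replaces metathesis by a lactone template. It sets out from 2. Wittig olefination and lactonisation with ethyl (triphenylphosphoranylidene)acetate in refluxing N,N-diethylaniline should give 5-hydroxy-7-methoxy-2H-chromen-2-one F1. Excess MeLi in THF (−78 → 0 °C) adds twice to the lactone carbonyl and opens the ring to 2-[(1Z)-3-hydroxy-3-methylbut-1-en-1-yl]-5-methoxybenzene-1,3-diol F2, which is kept away from acid. One equivalent of 4 with imidazole in DMF at high dilution ties one phenol to the tertiary alcohol as (5Z)-9-methoxy-4,4-dimethyl-2,2-di(propan-2-yl)-4H-1,3,2-benzodioxasilocin-7-ol F3. Silylation of the remaining phenol with 6 (imidazole, DMF) then returns to the route at 9.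

Step 8. The likely failures are migration of silicon from the ring oxygen to the newly formed alkoxide (or to the aryl carbanion), attack of butyllithium at silicon, and premature protonation of the aryllithium. Each would deprive step 9 of its free carbinol. The fallback avoids carbanions altogether. It sets out from 10 and uses a carbonylative Suzuki–Miyaura coupling (Pd(PPh3)4, anhydrous K2CO3, CO at 1 atm, anisole, 80 °C) with tert-butyl(dimethyl){4-[(E)-2-(4,4,5,5-tetramethyl-1,3,2-dioxaborolan-2-yl)ethenyl]phenoxy}silane F4. F4 is the same boronate as A10 and would be made by hydroboration of commercial tert-butyl(4-ethynylphenoxy)dimethylsilane with pinacolborane and catalytic Cp2Zr(H)Cl. The coupling gives the ketone directly and rejoins the route at 16, bypassing 15.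

Step 6. The likely failures are attack of the iodinating agent on the electron-rich cis alkene attached to ring A, substitution at the other free ring position, and ionisation of the tertiary allylic silyl ethers by traces of acid. The fallback introduces the halogen before any alkene exists. It sets out from 2. NIS (1.0 equiv, MeCN, 0 °C) should give 2,6-dihydroxy-3-iodo-4-methoxybenzaldehyde F5. Silylation with 6 as in step 3 gives 3-iodo-4-methoxy-2,6-bis({[(2-methylbut-3-en-2-yl)oxy]di(propan-2-yl)silyl}oxy)benzaldehyde F6, and methylenation as in step 4 gives 2-ethenyl-4-iodo-5-methoxy-1,3-bis({[(2-methylbut-3-en-2-yl)oxy]di(propan-2-yl)silyl}oxy)benzene F7. Ring-closing metathesis under the conditions of step 5 returns to the route at 10 when the tether on the oxygen next to iodine closes. Closure through the other tether would give the positional isomer (5Z)-8-iodo-9-methoxy-4,4-dimethyl-7-({[(2-methylbut-3-en-2-yl)oxy]di(propan-2-yl)silyl}oxy)-2,2-di(propan-2-yl)-4H-1,3,2-benzodioxasilocine F8, which is removed by chromatography.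

Step 1. The likely failures are over-methylation at a second hydroxyl and C-methylation of the phloroglucinol nucleus, because the three hydroxyls differ only moderately in acidity. The fallback replaces selective alkylation by selective dealkylation. It sets out from 1. Exhaustive O-methylation (excess Me2SO4, K2CO3, acetone, reflux) gives 2,4,6-trimethoxybenzaldehyde F9. Excess AlCl3 in CH2Cl2 should then cleave only the two methyl ethers ortho to the formyl group, through chelation to the carbonyl oxygen, and return to the route at 2.

## Further compounds

F1 | step 5 | 5-hydroxy-7-methoxy-2H-chromen-2-one | COc1cc(O)c2C=CC(=O)Oc2c1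
F2 | step 5 | 2-[(1Z)-3-hydroxy-3-methylbut-1-en-1-yl]-5-methoxybenzene-1,3-diol | COc1cc(O)c(/C=C\C(C)(C)O)c(O)c1
F3 | step 5 | (5Z)-9-methoxy-4,4-dimethyl-2,2-di(propan-2-yl)-4H-1,3,2-benzodioxasilocin-7-ol | COc1cc(O)c2/C=C\C(C)(C)O[Si](C(C)C)(C(C)C)Oc2c1
F4 | step 8 | tert-butyl(dimethyl){4-[(E)-2-(4,4,5,5-tetramethyl-1,3,2-dioxaborolan-2-yl)ethenyl]phenoxy}silane | CC1(C)OB(/C=C/c2ccc(O[Si](C)(C)C(C)(C)C)cc2)OC1(C)C
F5 | step 6 | 2,6-dihydroxy-3-iodo-4-methoxybenzaldehyde | COc1cc(O)c(C=O)c(O)c1I
F6 | step 6 | 3-iodo-4-methoxy-2,6-bis({[(2-methylbut-3-en-2-yl)oxy]di(propan-2-yl)silyl}oxy)benzaldehyde | COc1cc(O[Si](C(C)C)(C(C)C)OC(C)(C)C=C)c(C=O)c(O[Si](C(C)C)(C(C)C)OC(C)(C)C=C)c1I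
F7 | step 6 | 2-ethenyl-4-iodo-5-methoxy-1,3-bis({[(2-methylbut-3-en-2-yl)oxy]di(propan-2-yl)silyl}oxy)benzene | COc1cc(O[Si](C(C)C)(C(C)C)OC(C)(C)C=C)c(C=C)c(O[Si](C(C)C)(C(C)C)OC(C)(C)C=C)c1I
F8 | step 6 | (5Z)-8-iodo-9-methoxy-4,4-dimethyl-7-({[(2-methylbut-3-en-2-yl)oxy]di(propan-2-yl)silyl}oxy)-2,2-di(propan-2-yl)-4H-1,3,2-benzodioxasilocine | COc1cc2O[Si](C(C)C)(C(C)C)OC(C)(C)/C=C\c2c(O[Si](C(C)C)(C(C)C)OC(C)(C)C=C)c1I
F9 | step 1 | 2,4,6-trimethoxybenzaldehyde | COc1cc(OC)c(C=O)c(OC)c1
A1 | alternative 1 | 4-(1-hydroxyethyl)-2-[(Z)-3-hydroxy-3-methylbut-1-enyl]-5-methoxybenzene-1,3-diol (racemic) | COc1cc(O)c(/C=C\C(C)(C)O)c(O)c1C(C)O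
A2 | alternative 1 | 5-hydroxy-7-methoxy-2-oxo-2H-chromene-6-carbaldehyde | COc1cc2OC(=O)C=Cc2c(O)c1C=O
A3 | alternative 1 | 1-{2,4-dihydroxy-3-[(1Z)-3-hydroxy-3-methylbut-1-en-1-yl]-6-methoxyphenyl}ethan-1-one | COc1cc(O)c(/C=C\C(C)(C)O)c(O)c1C(C)=O
A4 | alternative 1 | 4-hydroxybenzaldehyde | O=Cc1ccc(O)cc1
A5 | alternative 2 | 5-methoxy-2-[(Z)-3-methyl-3-(triethylsilyloxy)but-1-enyl]-3-(triisopropylsilyloxy)phenol | COc1cc(O)c(/C=C\C(C)(C)O[Si](CC)(CC)CC)c(O[Si](C(C)C)(C(C)C)C(C)C)c1
A6 | alternative 2 | 3-methoxycyclobut-2-en-1-one | COC1=CC(=O)C1
A7 | alternative 2 | triethyl{[(3Z)-2-methyl-6-{[tri(propan-2-yl)silyl]oxy}hex-3-en-5-yn-2-yl]oxy}silane | CC(C)(O[Si](CC)(CC)CC)/C=C\C#CO[Si](C(C)C)(C(C)C)C(C)C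
A8 | alternative 3 | 2',4',4-tris-O-(tert-butyldimethylsilyl) derivative of the target | COc1cc(O[Si](C)(C)C(C)(C)C)c(/C=C\C(C)(C)O)c(O[Si](C)(C)C(C)(C)C)c1C(=O)/C=C/c1ccc(O[Si](C)(C)C(C)(C)C)cc1
A9 | alternative 3 | (3Z)-4-[2,6-bis({[tert-butyl(dimethyl)silyl]oxy})-3-iodo-4-methoxyphenyl]-2-methylbut-3-en-2-ol | COc1cc(O[Si](C)(C)C(C)(C)C)c(/C=C\C(C)(C)O)c(O[Si](C)(C)C(C)(C)C)c1I
A10 | alternative 3 | tert-butyl(dimethyl){4-[(E)-2-(4,4,5,5-tetramethyl-1,3,2-dioxaborolan-2-yl)ethenyl]phenoxy}silane | CC1(C)OB(/C=C/c2ccc(O[Si](C)(C)C(C)(C)C)cc2)OC1(C)C
A11 | alternative 3 | carbon monoxide | [C-]#[O+]
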